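**Plan**

Numbering (avarane skeleton): ring A = C1–C5 and C10; ring B = C5–C10; C11 = exocyclic CH2 on C4; C15 = benzylic CH2 on C9.
Retrosynthetic cuts, in order: phenol O–PMB; C15–aryl, with oxygen put back on C15 and C1 (arylmagnesium + lactol); C4=C11 (Wittig); C4–C5 (radical closure of ring A); C9–C10 and C7–C8 together (intramolecular Diels–Alder); ester O–C15; C1–C2.
Enabling feature: in ring B, the cis methyls on C8 and C9 plus C15 on C9 are the carbon skeleton of tiglic acid. C15 and C1 stand 1,4 across C9–C10, so one oxygen joins them in a five-membered C1–O–C15 lactone that ties the tiglate alkene C8=C9 to the diene C10=C5–C6=C7.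
Forward order: acyclic dienyl tiglate → ring B and the lactone in one step → ring A closed on the intact lactone → methylenation → arene added at C15 → both oxygens removed → phenol freed.
Stereochemistry: C1 (S) comes from a Ti–TADDOLate-catalysed dialkylzinc addition. C8, C9 and C10 come from the cycloaddition (tiglate geometry, exo tether, A(1,3)-controlled face). C5 comes from the lactone-locked radical closure, and C1 is then erased.

Key step: step 5

Remark: descriptors in names use the skeleton numbering above. The C4 carbinol of 12, the lactol carbon of 15 and the C15 carbinol carbon of 19 and 20 are expected as epimer mixtures, are written without configuration, and are all erased later.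

**Step 1**
Reactants: 1 (E)-3-methylpent-2-en-4-yn-1-ol
Product: 2 (E)-3-methylpent-2-en-4-ynal
Conditions: activated MnO2 (15 equiv), CH2Cl2, rt
Reagents that add atoms: none
Why: Manganese dioxide oxidation of an allylic alcohol is neutral and selective, so the E double bond and the terminal alkyne stay as they are and the volatile enynal can be used as a dried solution.

**Step 2**
Reactants: 2 (E)-3-methylpent-2-en-4-ynal; 3 2-(2-bromoethyl)-1,3-dioxolane
Product: 6 (3S,4E)-1-(1,3-dioxolan-2-yl)-5-methylhept-4-en-6-yn-3-ol, via Grignard reagent 4 (not isolated), via dialkylzinc 5 (not isolated)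
Conditions: 3, Mg, THF, 30 °C; ZnCl2 (0.5 equiv per RMgBr), Et2O, then 1,4-dioxane, filter; Ti(OiPr)4 (1.2 equiv), (R,R)-TADDOL–Ti(OiPr)2 (20 mol%), PhMe, −25 °C; then 2
Reagents that add atoms: none
Why: Titanium–TADDOLate-catalysed enantioselective addition of a functionalised dialkylzinc to an α,β-unsaturated aldehyde forms C1–C2; the (R,R)-ligand steers alkyl transfer to the Si face, which gives the (S)-carbinol at C1, the magnesium salts that would carry a racemic background reaction are removed as their dioxane complex, and without an amine base the alkyne C–H is not zincated at this temperature.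

**Step 3**
Reactants: 6 (3S,4E)-1-(1,3-dioxolan-2-yl)-5-methylhept-4-en-6-yn-3-ol
Product: 7 (3S,4E)-1-(1,3-dioxolan-2-yl)-5-methylhepta-4,6-dien-3-ol
Conditions: H2 (1 atm), Lindlar catalyst, quinoline, EtOAc, rt, stopped after one equivalent of H2
Reagents that add atoms: none
Why: Lindlar semihydrogenation stops at the vinyl group because the terminal alkyne binds the poisoned palladium surface far better than the diene that is formed, and it touches neither the E C5=C10 bond nor C1.

**Step 4**
Reactants: 7 (3S,4E)-1-(1,3-dioxolan-2-yl)-5-methylhepta-4,6-dien-3-ol; 8 tiglic acid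
Product: 9 dienyl tiglate, (3S,4E)-1-(1,3-dioxolan-2-yl)-5-methylhepta-4,6-dien-3-yl (2E)-2-methylbut-2-enoate
Conditions: 8 (1.3 equiv), DCC (1.3 equiv), DMAP (0.2 equiv), CH2Cl2, 0 °C → rt
Reagents that add atoms: none
Why: Steglich esterification works under neutral conditions that do not ionise the dienylic alcohol, proceeds with retention at C1 because only the O–H bond is broken, and cannot scramble tiglic acid, which is the more stable E isomer.

**Step 5**
Reactants: 9 dienyl tiglate
Product: 10 trans-fused cyclohexene γ-lactone, (3S,3aR,7S,7aR)-3-[2-(1,3-dioxolan-2-yl)ethyl]-4,7,7a-trimethyl-3a,6,7,7a-tetrahydro-2-benzofuran-1(3H)-one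
Conditions: 1,2-dichlorobenzene (0.01 M), BHT (10 mol%), Ar, base-washed sealed vessel, 190 °C
Reagents that add atoms: none
Why: A thermal, concerted and asynchronous [4+2] cycloaddition of the fused (type 1) intramolecular kind, the known reaction of penta-2,4-dienyl enoates, in which the tiglate alkene C8=C9 adds suprafacially to the s-cis diene C10=C5–C6=C7 and leaves the C5=C6 alkene. Ring B closes as a cyclohexene through both new bonds (C9–C10 and C7–C8), and the five-membered lactone C9–C10–C1–O–C15 closes through C9–C10 alone over the three-atom tether, which also imposes the C9-to-C10 regiochemistry that this 1,2-disubstituted diene would not secure in a bimolecular reaction. C8 and C9 are set by the E geometry of the tiglate (methyls cis), C10 by the E C5=C10 bond together with the tether-exo, methyl-endo transition state (C9 methyl trans to C10–H, trans-fused lactone), and the absolute sense of all three by C1. The step needs exo and facial selectivity, and both rest on the C5 methyl, which is cis to C1 on the diene: A(1,3) strain keeps C1–H in the diene plane, the ester oxygen on the reacting face and the side chain on the far face, whereas the tether-endo geometry would force two C1 substituents to straddle that methyl; a substituent at this diene position is known to sharpen both selectivities in this ester class. The dienophile is trisubstituted and the ester must leave its preferred Z conformation, so the reaction is slow and is run hot, dilute, with a radical inhibitor, in acid-free glass and in a moderately polar solvent that favours the reactive ester rotamer. Lewis acids are avoided because they would ionise the dienylic C1–O bond.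

**Step 6**
Reactants: 10 trans-fused cyclohexene γ-lactone
Product: 11 lactone aldehyde (1S,8S,9R,10R), 10 with the dioxolane replaced by the C4 aldehyde
Conditions: 1 M aq HCl, THF, rt
Reagents that add atoms: water, O
Why: Acid-catalysed acetal hydrolysis frees the C4 aldehyde, and the lactone, the trisubstituted alkene and all four stereocentres are inert to dilute aqueous acid at room temperature.

**Step 7**
Reactants: 11 lactone aldehyde
Product: 12 tricyclic hydroxy lactone (1S,5S,8S,9R,10R; C4 epimers)
Conditions: Fe(acac)3 (0.3 equiv), PhSiH3 (3 equiv), degassed EtOH (0.02 M), 60 °C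
Reagents that add atoms: none
Why: MHAT-initiated radical cyclisation of an alkene-tethered carbonyl compound, a known iron hydride reaction: hydrogen-atom transfer to C6 gives the tertiary C5 radical, which adds 6-exo-trig to the aldehyde carbon C4 to close ring A before the alkoxyl radical is reduced, and C5 is set by the lactone, which fixes ring B with the C9 methyl axial, holds C2 gauche to C5 on the C10–H face and places C1–H on the other face, so that the three-carbon chain can reach only the radical lobe anti to the C9 methyl (C5 methyl trans to C10–H, trans-decalin), while the C4 epimers are merged in step 8.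

**Step 8**
Reactants: 12 tricyclic hydroxy lactone
Product: 13 tricyclic keto lactone (1S,5S,8S,9R,10R)
Conditions: Dess–Martin periodinane (1.3 equiv), CH2Cl2, rt
Reagents that add atoms: none
Why: Dess–Martin oxidation turns both C4 epimers of the hindered secondary alcohol into one ketone under neutral conditions that leave the lactone alone.

**Step 9**
Reactants: 13 tricyclic keto lactone
Product: 14 tricyclic methylidene lactone (1S,5S,8S,9R,10R)
Conditions: Ph3PCH3Br (3 equiv), KHMDS (2.8 equiv), THF, 0 °C; then 13, rt → 50 °C
Reagents that add atoms: methyltriphenylphosphonium bromide, C[P+](c1ccccc1)(c1ccccc1)c1ccccc1.[Br-]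
Why: Wittig methylenation of a ketone next to a quaternary carbon is standard for this decalin type, the ylide prefers the ketone to the lactone carbonyl that is shielded by quaternary C9, and no stereocentre is enolisable because C5 and C9 are quaternary.

**Step 10**
Reactants: 14 tricyclic methylidene lactone
Product: 15 tricyclic lactol (1S,5S,8S,9R,10R; C15 epimers)
Conditions: DIBAL-H (1.1 equiv), CH2Cl2, −78 °C; aqueous work-up
Reagents that add atoms: none
Why: DIBAL-H partial reduction of a lactone stops at the lactol because the tetrahedral aluminium alkoxide is stable at −78 °C, and the isolated 1,1-disubstituted alkene does not react.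

**Step 11**
Reactants: 16 methyl 5-iodovanillate
Product: 17 methyl 3-iodo-5-methoxy-4-[(4-methoxyphenyl)methoxy]benzoate
Conditions: PMBCl (1.2 equiv), K2CO3 (1.5 equiv), DMF, 60 °C
Reagents that add atoms: 4-methoxybenzyl chloride, COc1ccc(CCl)cc1
Why: Williamson ether synthesis on the acidic phenol installs a PMB group that withstands organomagnesium reagents, hydride base and tin hydride and can later be removed oxidatively without acid or hydrogen.

**Step 12**
Reactants: 15 tricyclic lactol; 17 methyl 3-iodo-5-methoxy-4-[(4-methoxyphenyl)methoxy]benzoate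
Product: 19 C1,C15-diol (1S,5S,8S,9R,10R; C15 epimers), via arylmagnesium chloride 18 (not isolated)
Conditions: 17 (2.5 equiv), iPrMgCl·LiCl (2.4 equiv), THF, −40 °C; then 15, −40 → 0 °C
Reagents that add atoms: none
Why: Iodine–magnesium exchange with the turbo-Grignard reagent is faster than attack on the methyl ester at low temperature, and addition of an arylmagnesium to a lactol through its ring-opened hydroxy aldehyde is a standard route to 1,4-diols: the first equivalent deprotonates 15, strain in the doubly trans-fused lactol favours opening, the second equivalent forms the C15–aryl bond, and both C15 epimers are erased in step 14.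

**Step 13**
Reactants: 19 C1,C15-diol
Product: 20 C1,C15-bis(S-methyl xanthate)
Conditions: NaH (4 equiv), CS2 (10 equiv), THF, 0 °C → rt; then MeI (6 equiv), rt
Reagents that add atoms: carbon disulfide, S=C=S; iodomethane, CI
Why: Xanthate formation, the first half of the Barton–McCombie deoxygenation, converts both alkoxides into non-electrophilic xanthate salts before iodomethane is added, which avoids a cyclic thionocarbonate, and the benzoate and the alkene are inert.

**Step 14**
Reactants: 20 C1,C15-bis(S-methyl xanthate)
Product: 21 O-PMB polyfibrospongol A (5S,8S,9R,10S)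
Conditions: Bu3SnH (5 equiv), AIBN (0.2 equiv), PhMe, 100 °C
Reagents that add atoms: none
Why: Twofold Barton–McCombie deoxygenation: stannyl radical attack on each C=S releases a benzylic radical at C15 and a secondary radical at C1, both are quenched by tin hydride faster than they could attack the remote alkene, C15 has no β-hydrogen for elimination, and the auxiliary stereocentre C1 disappears while C5, C8, C9 and C10 are untouched.

**Step 15**
Reactants: 21 O-PMB polyfibrospongol A
Product: 22 polyfibrospongol A
Conditions: DDQ (1.3 equiv), CH2Cl2/pH 7 buffer (10:1), 0 °C → rt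
Reagents that add atoms: none
Why: Oxidative PMB cleavage with DDQ in buffered wet dichloromethane removes the benzyl group by hydride abstraction and hydrolysis, without acid or hydrogen, so the exocyclic C4=C11 alkene is not shifted into the ring and the methyl ester is not touched.

**Compound list**

1 | (E)-3-methylpent-2-en-4-yn-1-ol | C#C/C(C)=C/CO | starting material
2 | (E)-3-methylpent-2-en-4-ynal | C#C/C(C)=C/C=O | intermediate
3 | 2-(2-bromoethyl)-1,3-dioxolane | BrCCC1OCCO1 | starting material
4 | [2-(1,3-dioxolan-2-yl)ethyl]magnesium bromide | Br[Mg]CCC1OCCO1 | intermediate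
5 | bis[2-(1,3-dioxolan-2-yl)ethyl]zinc | C1COC(CC[Zn]CCC2OCCO2)O1 | intermediate
6 | (3S,4E)-1-(1,3-dioxolan-2-yl)-5-methylhept-4-en-6-yn-3-ol | C#C/C(C)=C/[C@H](CCC1OCCO1)O | intermediate
7 | (3S,4E)-1-(1,3-dioxolan-2-yl)-5-methylhepta-4,6-dien-3-ol | C=C/C(C)=C/[C@H](CCC1OCCO1)O | intermediate
8 | tiglic acid, (E)-2-methylbut-2-enoic acid | C/C=C(C)/C(=O)O | starting material
9 | dienyl tiglate, (3S,4E)-1-(1,3-dioxolan-2-yl)-5-methylhepta-4,6-dien-3-yl (2E)-2-methylbut-2-enoate | C=C/C(C)=C/[C@H](CCC1OCCO1)OC(=O)/C(C)=C/C | intermediate
10 | trans-fused cyclohexene γ-lactone, (3S,3aR,7S,7aR)-3-[2-(1,3-dioxolan-2-yl)ethyl]-4,7,7a-trimethyl-3a,6,7,7a-tetrahydro-2-benzofuran-1(3H)-one | C1(CC[C@@H]2OC(=O)[C@]3(C)[C@@H](C)CC=C(C)[C@@H]23)OCCO1 | intermediate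
11 | lactone aldehyde (1S,8S,9R,10R): 10 with CHO (C4) in place of the dioxolane | O=CCC[C@@H]1OC(=O)[C@]2(C)[C@@H](C)CC=C(C)[C@@H]12 | intermediate
12 | tricyclic hydroxy lactone (1S,5S,8S,9R,10R): trans-decalin with methyls on C5, C8 and C9, C4–OH (epimers) and the γ-lactone C1–O–C15(=O)–C9 | OC1CC[C@@H]2OC(=O)[C@]3(C)[C@@H](C)CC[C@@]1(C)[C@@H]23 | intermediate
13 | tricyclic keto lactone (1S,5S,8S,9R,10R): 12 with C4=O | O=C1CC[C@@H]2OC(=O)[C@]3(C)[C@@H](C)CC[C@@]1(C)[C@@H]23 | intermediate
14 | tricyclic methylidene lactone (1S,5S,8S,9R,10R): 13 with C4=CH2 | C=C1CC[C@@H]2OC(=O)[C@]3(C)[C@@H](C)CC[C@@]1(C)[C@@H]23 | intermediate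
15 | tricyclic lactol (1S,5S,8S,9R,10R): 14 with C15H(OH), epimers | C=C1CC[C@@H]2OC(O)[C@]3(C)[C@@H](C)CC[C@@]1(C)[C@@H]23 | intermediate
16 | methyl 5-iodovanillate, methyl 4-hydroxy-3-iodo-5-methoxybenzoate | COC(=O)c1cc(I)c(O)c(OC)c1 | starting material
17 | methyl 3-iodo-5-methoxy-4-[(4-methoxyphenyl)methoxy]benzoate | COC(=O)c1cc(I)c(OCc2ccc(OC)cc2)c(OC)c1 | intermediate
18 | arylmagnesium chloride from 17 (MgCl in place of I) | COC(=O)c1cc([Mg]Cl)c(OCc2ccc(OC)cc2)c(OC)c1 | intermediate
19 | C1,C15-diol (1S,5S,8S,9R,10R): trans-decalin with C4=CH2, C1–OH and C9–CH(OH)Ar (C15 epimers), Ar = 5-methoxycarbonyl-3-methoxy-2-(PMB-oxy)phenyl | C=C1CC[C@H](O)[C@H]2[C@](C)(C(O)c3cc(C(=O)OC)cc(OC)c3OCc4ccc(OC)cc4)[C@@H](C)CC[C@]12C | intermediate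
20 | C1,C15-bis(S-methyl xanthate) of 19 | C=C1CC[C@H](OC(=S)SC)[C@H]2[C@](C)(C(OC(=S)SC)c3cc(C(=O)OC)cc(OC)c3OCc4ccc(OC)cc4)[C@@H](C)CC[C@]12C | intermediate
21 | O-PMB polyfibrospongol A (5S,8S,9R,10S) | C=C1CCC[C@H]2[C@](C)(Cc3cc(C(=O)OC)cc(OC)c3OCc4ccc(OC)cc4)[C@@H](C)CC[C@]12C | intermediate
22 | polyfibrospongol A, methyl 4-hydroxy-3-methoxy-5-{[(1R,2S,4aS,8aS)-1,2,4a-trimethyl-5-methylidenedecahydronaphthalen-1-yl]methyl}benzoate | C=C1CCC[C@H]2[C@](C)(Cc3cc(C(=O)OC)cc(OC)c3O)[C@@H](C)CC[C@]12C | target

**Step count**

Total step count: 15. Longest linear sequence: 14 (steps 1–10 and 12–15, from 1).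

**Steps most likely to fail**

Step 5. The cycloaddition may be too slow, so that thermal loss of tiglic acid from the dienylic ester or oligomerisation of the diene overtakes it.
- The fallback keeps both ring closures and activates the dienophile with a second carbonyl group on C8, which is afterwards cut down to the C8 methyl.
- It sets out from dienol 7. Steglich esterification with mesaconic acid 4-methyl ester F1 gives the dienyl methyl mesaconate F2. F1 comes from partial Fischer esterification of commercial mesaconic acid, in which the carboxyl group on the methyl-bearing carbon stays free.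
- F2 is a fumarate-type triene of the kind that cyclises in refluxing toluene with the terminal ester endo. That is the same tether-exo geometry, and it leads to the lactone ester F3.
- SN2 cleavage of the methyl ester by iodide (LiI, EtOAc, reflux) spares the secondary lactone C–O bond and gives the lactone acid F4.
- Isobutyl chloroformate and N-methylmorpholine give the mixed anhydride F5, which NaBH4 reduces at −15 °C to the primary alcohol F6.
- Appel iodination gives the iodide F7, and Bu3SnH/AIBN reduces C–I to the C8 methyl group. This brings the sequence back at lactone 10.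

Step 7. Addition of the tertiary radical to the aldehyde is reversible and builds some ring strain, so premature hydrogen transfer to C5 (net hydrogenation) or silane reduction of the aldehyde may win.
- The fallback changes the acceptor from C=O to C≡N and sets out from aldehyde 11.
- Hydroxylamine gives the oxime F8, and acetic anhydride dehydrates it to the nitrile F9.
- Iron hydride conditions then close C5–C4 onto the nitrile. This is a known HAT-initiated alkene–nitrile cyclisation in which the iminyl radical hardly fragments back and the acceptor is inert to the silane.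
- The ketimine F10 is hydrolysed on aqueous work-up, and the sequence returns at ketone 13, so step 8 is saved.
- The lactone lock on the C5 face is unchanged.

Step 12. At the low temperature that the ester-bearing arylmagnesium tolerates, ring opening of the lactolate and attack on the neopentyl aldehyde may be too slow, and warming brings self-condensation of the reagent.
- The fallback masks the ester as a carboxylate and sets out from iodide 17. Saponification (LiOH, THF/H2O) gives the iodo acid F11.
- MeMgCl deprotonates F11, and iPrMgCl·LiCl then exchanges the iodine to give the magnesiated carboxylate F12. This species has no electrophilic site and can be stirred with lactol 15 at room temperature.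
- Work-up gives the dihydroxy acid F13. K2CO3/MeI in DMF methylates only the carboxylate, which returns the sequence at diol 19.

**Further compounds**

F1 | step 5 | mesaconic acid 4-methyl ester, (E)-4-methoxy-2-methyl-4-oxobut-2-enoic acid | OC(=O)/C(C)=C/C(=O)OC
F2 | step 5 | dienyl methyl mesaconate (9 with CO2Me in place of the terminal methyl of the enoate) | C=C/C(C)=C/[C@H](CCC1OCCO1)OC(=O)/C(C)=C/C(=O)OC
F3 | step 5 | lactone ester (10 with CO2Me in place of the C8 methyl) | C1(CC[C@@H]2OC(=O)[C@]3(C)[C@@H](C(=O)OC)CC=C(C)[C@@H]23)OCCO1
F4 | step 5 | lactone acid (10 with CO2H in place of the C8 methyl) | C1(CC[C@@H]2OC(=O)[C@]3(C)[C@@H](C(=O)O)CC=C(C)[C@@H]23)OCCO1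
F5 | step 5 | mixed anhydride of F4 with isobutyl carbonate | C1(CC[C@@H]2OC(=O)[C@]3(C)[C@@H](C(=O)OC(=O)OCC(C)C)CC=C(C)[C@@H]23)OCCO1
F6 | step 5 | primary alcohol (10 with CH2OH in place of the C8 methyl) | C1(CC[C@@H]2OC(=O)[C@]3(C)[C@@H](CO)CC=C(C)[C@@H]23)OCCO1
F7 | step 5 | iodide (10 with CH2I in place of the C8 methyl) | C1(CC[C@@H]2OC(=O)[C@]3(C)[C@@H](CI)CC=C(C)[C@@H]23)OCCO1
F8 | step 7 | oxime of aldehyde 11 | ON=CCC[C@@H]1OC(=O)[C@]2(C)[C@@H](C)CC=C(C)[C@@H]12
F9 | step 7 | nitrile (11 with C4≡N in place of CHO) | N#CCC[C@@H]1OC(=O)[C@]2(C)[C@@H](C)CC=C(C)[C@@H]12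
F10 | step 7 | ketimine (13 with C4=NH) | N=C1CC[C@@H]2OC(=O)[C@]3(C)[C@@H](C)CC[C@@]1(C)[C@@H]23
F11 | step 12 | iodo acid, 3-iodo-5-methoxy-4-[(4-methoxyphenyl)methoxy]benzoic acid | OC(=O)c1cc(I)c(OCc2ccc(OC)cc2)c(OC)c1
F12 | step 12 | magnesiated carboxylate from F11 | Cl[Mg]OC(=O)c1cc([Mg]Cl)c(OCc2ccc(OC)cc2)c(OC)c1
F13 | step 12 | dihydroxy acid (19 with CO2H in place of CO2Me) | C=C1CC[C@H](O)[C@H]2[C@](C)(C(O)c3cc(C(=O)O)cc(OC)c3OCc4ccc(OC)cc4)[C@@H](C)CC[C@]12C
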